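Everything rests on building ring B around the ketone instead of forcing two hindered arenes together. In ring B the aroyl-bearing carbon sits between the phenolic C–O carbon and the carbon carrying the CH2 link to pyrone ring C, and three CH carbons complete the ring. This pattern lets the ketone carbon begin as the ring A-bearing alkyne carbon of a (Z)-2-en-4-ynal, the ketone oxygen as its aldehyde oxygen, and the C–O/CH edge as ethoxyacetylene. One gold-catalysed pyrylium benzannulation forms two C–C bonds, closes ring B and releases the tetra-ortho-substituted diaryl ketone. The precursor is a linear enynal with a silyloxyethyl branch, made by Sonogashira coupling.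

Key step: step 8

Remark on the chemistry: the target has no stereocentre and ring C is drawn as the 4-hydroxy-2-pyrone tautomer. The only geometric element to control is the enal double bond, where CHO and the alkynyl group must be cis (Z by the CIP rules, because alkynyl outranks the silyloxyethyl chain).

Step 1
Reactants: 1 but-3-yn-1-ol
Product: 2 4-(triisopropylsilyloxy)but-1-yne
Conditions: TIPSCl, imidazole, CH2Cl2, 0 °C to rt
Reagents that add atoms: chlorotriisopropylsilane, CC(C)[Si](Cl)(C(C)C)C(C)C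
Why: Imidazole-assisted silylation of a primary alcohol is routine, and the bulky TIPS ether is chosen because it survives n-BuLi, aluminium hydride and amines and its oxygen is too hindered to add to a gold-activated alkyne in step 8.

Step 2
Reactants: 2 4-(triisopropylsilyloxy)but-1-yne
Product: 4 5-(triisopropylsilyloxy)pent-2-yn-1-ol, via lithium acetylide 3 (not isolated)
Conditions: n-BuLi, THF, −78 °C; (CH2O)n, −78 °C to rt; H2O
Reagents that add atoms: paraformaldehyde (reacts as formaldehyde), C=O
Why: Deprotonation of the terminal alkyne and 1,2-addition of the acetylide to formaldehyde (alkyne hydroxymethylation) is standard and touches no other group.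

Step 3
Reactants: 4 5-(triisopropylsilyloxy)pent-2-yn-1-ol
Product: 6 (Z)-3-iodo-5-(triisopropylsilyloxy)pent-2-en-1-ol, via cyclic vinylalanate 5 (not isolated)
Conditions: NaAlH2(OCH2CH2OMe)2, THF, 0 °C to rt; N-iodosuccinimide, −78 °C; H2O
Reagents that add atoms: N-iodosuccinimide, O=C1CCC(=O)N1I
Why: Alkoxide-directed trans-hydroalumination of a propargylic alcohol puts aluminium on C3 inside the five-membered alanate 5, and iododealumination with retention should give only the Z-iodide, which fixes C1 cis to the future alkyne.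

Step 4
Reactants: 7 1-ethyl-3,5-dimethoxybenzene
Product: 9 2-ethyl-4,6-dimethoxybenzaldehyde, via aryl iminium chloride 8 (not isolated)
Conditions: POCl3, DMF, 0 °C to 70 °C; ice-water
Reagents that add atoms: N,N-dimethylformamide, CN(C)C=O; water, O
Why: Vilsmeier–Haack formylation of 5-alkylresorcinol dimethyl ethers goes to the carbon that is para to one methoxy group and ortho to the other, next to the alkyl group, which is the substitution pattern of ring A.

Step 5
Reactants: 9 2-ethyl-4,6-dimethoxybenzaldehyde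
Product: 10 1-ethyl-2-ethynyl-3,5-dimethoxybenzene
Conditions: dimethyl (1-diazo-2-oxopropyl)phosphonate, K2CO3, MeOH, rt
Reagents that add atoms: dimethyl (1-diazo-2-oxopropyl)phosphonate, CC(=O)C(=[N+]=[N-])P(=O)(OC)OC
Why: Seyferth–Gilbert homologation in the Ohira–Bestmann variant turns an aryl aldehyde into the terminal alkyne by olefination, loss of N2 and a 1,2-hydride shift under mild base, and it avoids cross-coupling at a doubly ortho-substituted, electron-rich aryl halide.

Step 6
Reactants: 6 (Z)-3-iodo-5-(triisopropylsilyloxy)pent-2-en-1-ol; 10 1-ethyl-2-ethynyl-3,5-dimethoxybenzene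
Product: 11 (Z)-5-(2-ethyl-4,6-dimethoxyphenyl)-3-[2-(triisopropylsilyloxy)ethyl]pent-2-en-4-yn-1-ol
Conditions: PdCl2(PPh3)2 (3 mol %), CuI (5 mol %), Et3N, THF, degassed, rt
Reagents that add atoms: none
Why: Sonogashira coupling of a vinyl iodide runs at room temperature with retention of alkene geometry (oxidative addition to zerovalent palladium and reductive elimination are both stereoretentive), the bulk of ring A lies far from the reacting alkyne terminus, and the low temperature should keep the enynol from cycloisomerising to a furan.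

Step 7
Reactants: 11 (Z)-5-(2-ethyl-4,6-dimethoxyphenyl)-3-[2-(triisopropylsilyloxy)ethyl]pent-2-en-4-yn-1-ol
Product: 12 (Z)-5-(2-ethyl-4,6-dimethoxyphenyl)-3-[2-(triisopropylsilyloxy)ethyl]pent-2-en-4-ynal
Conditions: MnO2 (excess), CH2Cl2, rt; used without storage
Reagents that add atoms: none
Why: Allylic oxidation with MnO2 is neutral and heterogeneous, stops at the aldehyde and should leave the trisubstituted Z double bond, the alkyne and the silyl ether untouched.

Step 8
Reactants: 12 (Z)-5-(2-ethyl-4,6-dimethoxyphenyl)-3-[2-(triisopropylsilyloxy)ethyl]pent-2-en-4-ynal; 13 ethoxyacetylene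
Product: 16 (2-ethyl-4,6-dimethoxyphenyl){2-ethoxy-6-[2-(triisopropylsilyloxy)ethyl]phenyl}methanone, via aurated pyrylium 14 (not isolated), via oxa-bridged adduct 15 (not isolated)
Conditions: AuBr3 (5–10 mol %), 4 Å MS, ClCH2CH2Cl, rt; 13 (3 equiv, hexane solution) by syringe pump, rt to 50 °C
Reagents that add atoms: none
Why: Proposed new method: AuBr3 binds the alkyne of 12, whose ring A-bearing carbon is the electrophilic end because the 2,4-dimethoxyaryl donor and the conjugated enal polarise it in the same sense, so the cis-placed aldehyde oxygen closes the transient six-membered pyrylium 14 in the 6-endo-dig mode. The nucleophilic CH terminus of 13 adds to the oxocarbenium carbon (the old CHO carbon) and the ethoxy-stabilised ketenium carbon is captured by the nucleophilic carbon that bears gold, which closes carbocyclic ring B in a stepwise formal [4+2] cycloaddition and gives bridged adduct 15. Departure of AuBr3 from that carbon together with cleavage of the bridgehead C–O bond aromatises ring B and leaves the old aldehyde oxygen as the ketone oxygen of 16. The closest known reaction type is the AuBr3- or Cu(OTf)2-catalysed benzannulation of ortho-alkynylbenzaldehydes and acyclic enynals with alkynes or enols to aryl ketones, and the untested element is an ynol ether as the two-carbon partner. The step needs regiocontrol (OEt next to the aroyl group), which the strong polarisation of the ynol ether secures, and preference for pyrylium capture over gold-induced loss of 13, which slow addition, molecular sieves and pre-complexation of 12 are meant to secure. No stereocentre remains in 16, and methyl and TIPS ethers are used because they neither migrate nor add to an alkyne activated by trivalent gold.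

Step 9
Reactants: 16 (2-ethyl-4,6-dimethoxyphenyl){2-ethoxy-6-[2-(triisopropylsilyloxy)ethyl]phenyl}methanone
Product: 17 [2-ethoxy-6-(2-hydroxyethyl)phenyl](2-ethyl-4,6-dimethoxyphenyl)methanone
Conditions: Bu4NF, THF, 0 °C to rt; H2O
Reagents that add atoms: none
Why: Fluoride-induced desilylation is selective for the Si–O bond, and the non-enolisable, hindered diaryl ketone and the aryl ethers are inert to it.

Step 10
Reactants: 17 [2-ethoxy-6-(2-hydroxyethyl)phenyl](2-ethyl-4,6-dimethoxyphenyl)methanone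
Product: 19 2-[3-ethoxy-2-(2-ethyl-4,6-dimethoxybenzoyl)phenyl]acetic acid, via arylacetaldehyde 18 (not isolated)
Conditions: TEMPO (20 mol %), PhI(OAc)2 (2.5 equiv), MeCN/H2O 1:1, rt
Reagents that add atoms: water, O
Why: Oxoammonium oxidation (TEMPO/PhI(OAc)2) in aqueous acetonitrile carries a primary alcohol through the aldehyde hydrate to the acid in one flask, without chlorinating or strongly acidic oxidants that could attack electron-rich ring A.

Step 11
Reactants: 19 2-[3-ethoxy-2-(2-ethyl-4,6-dimethoxybenzoyl)phenyl]acetic acid; 20 2,2,6-trimethyl-4H-1,3-dioxin-4-one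
Product: 23 6-{3-[3-ethoxy-2-(2-ethyl-4,6-dimethoxybenzoyl)phenyl]-2-oxopropyl}-2,2-dimethyl-4H-1,3-dioxin-4-one, via acyl imidazolide 21 (not isolated), via lithium dienolate 22 (not isolated)
Conditions: 19, 1,1'-carbonyldiimidazole, THF, rt; added to 22 [20 (3.5 equiv), LiN(SiMe3)2, THF, −78 °C], −78 to −20 °C; AcOH
Reagents that add atoms: none
Why: Claisen-type γ-C-acylation of the vinylogous lithium enolate of the dioxinone with an N-acylimidazole is an established way to 6-(2-oxoalkyl)dioxinones, the excess dienolate absorbs the imidazole N–H and the acidic product, and the tetra-ortho-substituted ketone is too shielded to be attacked.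

Step 12
Reactants: 23 6-{3-[3-ethoxy-2-(2-ethyl-4,6-dimethoxybenzoyl)phenyl]-2-oxopropyl}-2,2-dimethyl-4H-1,3-dioxin-4-one
Product: 25 6-{[3-ethoxy-2-(2-ethyl-4,6-dimethoxybenzoyl)phenyl]methyl}-4-hydroxy-2H-pyran-2-one, via acylketene 24 (not isolated)
Conditions: toluene, 110 °C
Reagents that add atoms: none
Why: Thermal retro-hetero-Diels–Alder loss of acetone gives an acylketene that the enol oxygen of the δ-ketone traps intramolecularly to close ring C, and the neutral medium offers no acid or base to drive an aldol attack on the diaryl ketone or a decarboxylation.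

Step 13
Reactants: 25 6-{[3-ethoxy-2-(2-ethyl-4,6-dimethoxybenzoyl)phenyl]methyl}-4-hydroxy-2H-pyran-2-one
Product: 26 6-{[2-(2-ethyl-4,6-dihydroxybenzoyl)-3-hydroxyphenyl]methyl}-4-hydroxy-2H-pyran-2-one (CNP0234555.0)
Conditions: BBr3 (10 equiv), CH2Cl2, −78 °C to rt; H2O
Reagents that add atoms: none
Why: Lewis-acid ether cleavage with BBr3 (boron on oxygen, bromide attack at the alkyl carbon) is accelerated by chelation for the methyl and ethyl ethers ortho to the ketone and reaches the para methyl ether at room temperature, while the hydroxypyrone is only held as a borate that water releases.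

Compound list
1 | but-3-yn-1-ol | C#CCCO | starting material
2 | 4-(triisopropylsilyloxy)but-1-yne | C#CCCO[Si](C(C)C)(C(C)C)C(C)C | intermediate
3 | [4-(triisopropylsilyloxy)but-1-yn-1-yl]lithium | [Li]C#CCCO[Si](C(C)C)(C(C)C)C(C)C | intermediate
4 | 5-(triisopropylsilyloxy)pent-2-yn-1-ol | OCC#CCCO[Si](C(C)C)(C(C)C)C(C)C | intermediate
5 | sodium 2,2-bis(2-methoxyethoxy)-3-[2-(triisopropylsilyloxy)ethyl]-2,5-dihydro-1,2-oxaluminol-2-uide (five-membered ring O–Al–C3=C2–C1) | [Na+].COCCO[Al-]1(OCCOC)OCC=C1CCO[Si](C(C)C)(C(C)C)C(C)C | intermediate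
6 | (Z)-3-iodo-5-(triisopropylsilyloxy)pent-2-en-1-ol | OC/C=C(\I)CCO[Si](C(C)C)(C(C)C)C(C)C | intermediate
7 | 1-ethyl-3,5-dimethoxybenzene | CCc1cc(OC)cc(OC)c1 | starting material
8 | N-[(2-ethyl-4,6-dimethoxyphenyl)methylidene]-N-methylmethanaminium chloride | CCc1cc(OC)cc(OC)c1C=[N+](C)C.[Cl-] | intermediate
9 | 2-ethyl-4,6-dimethoxybenzaldehyde | CCc1cc(OC)cc(OC)c1C=O | intermediate
10 | 1-ethyl-2-ethynyl-3,5-dimethoxybenzene | C#Cc1c(CC)cc(OC)cc1OC | intermediate
11 | (Z)-5-(2-ethyl-4,6-dimethoxyphenyl)-3-[2-(triisopropylsilyloxy)ethyl]pent-2-en-4-yn-1-ol | OC/C=C(/CCO[Si](C(C)C)(C(C)C)C(C)C)C#Cc1c(CC)cc(OC)cc1OC | intermediate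
12 | (Z)-5-(2-ethyl-4,6-dimethoxyphenyl)-3-[2-(triisopropylsilyloxy)ethyl]pent-2-en-4-ynal | O=C/C=C(/CCO[Si](C(C)C)(C(C)C)C(C)C)C#Cc1c(CC)cc(OC)cc1OC | intermediate
13 | ethoxyacetylene | CCOC#C | starting material
14 | 2-(2-ethyl-4,6-dimethoxyphenyl)-4-[2-(triisopropylsilyloxy)ethyl]pyrylium-3-yl tribromoaurate (zwitterion) | CCc1cc(OC)cc(OC)c1-c1[o+]ccc(CCO[Si](C(C)C)(C(C)C)C(C)C)c1[Au-](Br)(Br)Br | intermediate
15 | 3-(2-ethyl-4,6-dimethoxyphenyl)-8-ethoxy-5-[2-(triisopropylsilyloxy)ethyl]-2-oxoniabicyclo[2.2.2]octa-2,5,7-trien-4-yl tribromoaurate (zwitterion, racemic, transient) | CCOC1=CC2C=C(CCO[Si](C(C)C)(C(C)C)C(C)C)C1([Au-](Br)(Br)Br)C(=[O+]2)c1c(CC)cc(OC)cc1OC | intermediate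
16 | (2-ethyl-4,6-dimethoxyphenyl){2-ethoxy-6-[2-(triisopropylsilyloxy)ethyl]phenyl}methanone | CCc1cc(OC)cc(OC)c1C(=O)c1c(OCC)cccc1CCO[Si](C(C)C)(C(C)C)C(C)C | intermediate
17 | [2-ethoxy-6-(2-hydroxyethyl)phenyl](2-ethyl-4,6-dimethoxyphenyl)methanone | CCc1cc(OC)cc(OC)c1C(=O)c1c(OCC)cccc1CCO | intermediate
18 | 2-[3-ethoxy-2-(2-ethyl-4,6-dimethoxybenzoyl)phenyl]acetaldehyde | CCc1cc(OC)cc(OC)c1C(=O)c1c(OCC)cccc1CC=O | intermediate
19 | 2-[3-ethoxy-2-(2-ethyl-4,6-dimethoxybenzoyl)phenyl]acetic acid | CCc1cc(OC)cc(OC)c1C(=O)c1c(OCC)cccc1CC(=O)O | intermediate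
20 | 2,2,6-trimethyl-4H-1,3-dioxin-4-one | CC1=CC(=O)OC(C)(C)O1 | starting material
21 | 2-[3-ethoxy-2-(2-ethyl-4,6-dimethoxybenzoyl)phenyl]-1-(imidazol-1-yl)ethanone | CCc1cc(OC)cc(OC)c1C(=O)c1c(OCC)cccc1CC(=O)n1ccnc1 | intermediate
22 | lithium 2,2-dimethyl-6-methylidene-1,3-dioxin-4-olate | [Li]OC1=CC(=C)OC(C)(C)O1 | intermediate
23 | 6-{3-[3-ethoxy-2-(2-ethyl-4,6-dimethoxybenzoyl)phenyl]-2-oxopropyl}-2,2-dimethyl-4H-1,3-dioxin-4-one | CCc1cc(OC)cc(OC)c1C(=O)c1c(OCC)cccc1CC(=O)CC1=CC(=O)OC(C)(C)O1 | intermediate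
24 | 6-[3-ethoxy-2-(2-ethyl-4,6-dimethoxybenzoyl)phenyl]-3,5-dioxohex-1-en-1-one (acylketene) | CCc1cc(OC)cc(OC)c1C(=O)c1c(OCC)cccc1CC(=O)CC(=O)C=C=O | intermediate
25 | 6-{[3-ethoxy-2-(2-ethyl-4,6-dimethoxybenzoyl)phenyl]methyl}-4-hydroxy-2H-pyran-2-one | CCc1cc(OC)cc(OC)c1C(=O)c1c(OCC)cccc1Cc1cc(O)cc(=O)o1 | intermediate
26 | 6-{[2-(2-ethyl-4,6-dihydroxybenzoyl)-3-hydroxyphenyl]methyl}-4-hydroxy-2H-pyran-2-one (CNP0234555.0) | CCc1cc(O)cc(O)c1C(=O)c1c(O)cccc1Cc1cc(O)cc(=O)o1 | target

Total step count: 13. Longest linear sequence: 11 steps (1, 2, 3, 6, 7, 8, 9, 10, 11, 12, 13); steps 4 and 5 form the ring A branch.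

Steps most likely to fail

Step 8. Several processes could defeat the step.
- Gold-promoted hydration or oligomerisation of the ynol ether may outrun its capture.
- The free aldehyde may undergo carbonyl–ynol ether metathesis to a dienoate.
- A 5-exo-dig closure to a furyl gold carbene may compete with pyrylium formation.
- Capture of the ketenium ion at the crowded gold-bearing carbon may be too slow.

The fallback uses only known chemistry, sets out from 9 and comes back at 16. Ring B is bought rather than built, and the ketone is made by aryllithium addition and oxidation. Purchased 2-bromo-3-hydroxybenzaldehyde F1 is O-ethylated (EtI, K2CO3, DMF) to 2-bromo-3-ethoxybenzaldehyde F2. Wittig methylenation (Ph3PCH3Br, KOtBu, THF) gives 2-bromo-1-ethenyl-3-ethoxybenzene F3. Hydroboration with 9-BBN gives the B-alkyl borane F4, which H2O2/NaOH oxidises to 2-(2-bromo-3-ethoxyphenyl)ethanol F5. Silylation (TIPSCl, imidazole) gives the aryl bromide TIPS ether F6. Bromine–lithium exchange (n-BuLi, THF, −78 °C) gives the aryllithium F7, which adds to aldehyde 9 to give the racemic diaryl carbinol F8. Dess–Martin oxidation of F8 gives 16.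

Step 11. Proton transfer from the acidic ArCH2 group of the acyl imidazolide to the basic dienolate (enolisation, ketene formation, self-condensation) may compete with C-acylation, and some O-acylation is possible. The fallback sets out from 17 and 20 and comes back at 23. The C–C bond is made by Lewis-acid addition to an aldehyde instead of acyl substitution under base. Alcohol 17 is oxidised with Dess–Martin periodinane only as far as aldehyde 18, which is now isolated. Dienolate 22 is trapped with Me3SiCl as the silyl dienol ether F9. A vinylogous Mukaiyama aldol reaction (BF3·OEt2, CH2Cl2, −78 °C) joins 18 and F9 at the γ-carbon to give the racemic δ-hydroxy dioxinone F10. Dess–Martin oxidation of F10 gives 23.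

Step 13. The non-chelated para methyl ether of ring A may be cleaved slowly. Long exposure to excess BBr3 and HBr could then erode the pyrone-bearing polyphenol by condensation or ring opening. The fallback sets out from 19 and comes back at 26. The harsh dealkylation is moved ahead of ring C, and the phenols travel as acid-labile acetals. BBr3 (CH2Cl2, −78 °C to rt) on the robust acid 19 should give the trihydroxy acid F11. NaH and MOMCl (DMF, 0 °C) give the tris(methoxymethyl) ether methoxymethyl ester F12, and LiOH (THF/H2O) frees the tris(methoxymethyl) ether acid F13. Activation with 1,1'-carbonyldiimidazole gives the acyl imidazolide F14, which reacts with dienolate 22 as in step 11 to give the keto-dioxinone F15. Thermolysis in toluene at 110 °C, by way of the acylketene F16, gives the protected pyrone F17. Treatment with 2 M aq. HCl in THF at 40 °C removes the three acetals and gives 26.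

Further compounds
F1 | step 8 | 2-bromo-3-hydroxybenzaldehyde (purchased) | O=Cc1cccc(O)c1Br
F2 | step 8 | 2-bromo-3-ethoxybenzaldehyde | CCOc1cccc(C=O)c1Br
F3 | step 8 | 2-bromo-1-ethenyl-3-ethoxybenzene | CCOc1cccc(C=C)c1Br
F4 | step 8 | 9-[2-(2-bromo-3-ethoxyphenyl)ethyl]-9-borabicyclo[3.3.1]nonane | CCOc1cccc(CCB2C3CCCC2CCC3)c1Br
F5 | step 8 | 2-(2-bromo-3-ethoxyphenyl)ethanol | CCOc1cccc(CCO)c1Br
F6 | step 8 | [2-(2-bromo-3-ethoxyphenyl)ethoxy]triisopropylsilane | CCOc1cccc(CCO[Si](C(C)C)(C(C)C)C(C)C)c1Br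
F7 | step 8 | {2-ethoxy-6-[2-(triisopropylsilyloxy)ethyl]phenyl}lithium | CCOc1cccc(CCO[Si](C(C)C)(C(C)C)C(C)C)c1[Li]
F8 | step 8 | (2-ethyl-4,6-dimethoxyphenyl){2-ethoxy-6-[2-(triisopropylsilyloxy)ethyl]phenyl}methanol, racemic | CCc1cc(OC)cc(OC)c1C(O)c1c(OCC)cccc1CCO[Si](C(C)C)(C(C)C)C(C)C
F9 | step 11 | [(2,2-dimethyl-6-methylidene-1,3-dioxin-4-yl)oxy]trimethylsilane | C=C1C=C(O[Si](C)(C)C)OC(C)(C)O1
F10 | step 11 | 6-{3-[3-ethoxy-2-(2-ethyl-4,6-dimethoxybenzoyl)phenyl]-2-hydroxypropyl}-2,2-dimethyl-4H-1,3-dioxin-4-one, racemic | CCc1cc(OC)cc(OC)c1C(=O)c1c(OCC)cccc1CC(O)CC1=CC(=O)OC(C)(C)O1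
F11 | step 13 | 2-[2-(2-ethyl-4,6-dihydroxybenzoyl)-3-hydroxyphenyl]acetic acid | CCc1cc(O)cc(O)c1C(=O)c1c(O)cccc1CC(=O)O
F12 | step 13 | methoxymethyl 2-{2-[2-ethyl-4,6-bis(methoxymethoxy)benzoyl]-3-(methoxymethoxy)phenyl}acetate | CCc1cc(OCOC)cc(OCOC)c1C(=O)c1c(OCOC)cccc1CC(=O)OCOC
F13 | step 13 | 2-{2-[2-ethyl-4,6-bis(methoxymethoxy)benzoyl]-3-(methoxymethoxy)phenyl}acetic acid | CCc1cc(OCOC)cc(OCOC)c1C(=O)c1c(OCOC)cccc1CC(=O)O
F14 | step 13 | 2-{2-[2-ethyl-4,6-bis(methoxymethoxy)benzoyl]-3-(methoxymethoxy)phenyl}-1-(imidazol-1-yl)ethanone | CCc1cc(OCOC)cc(OCOC)c1C(=O)c1c(OCOC)cccc1CC(=O)n1ccnc1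
F15 | step 13 | 6-(3-{2-[2-ethyl-4,6-bis(methoxymethoxy)benzoyl]-3-(methoxymethoxy)phenyl}-2-oxopropyl)-2,2-dimethyl-4H-1,3-dioxin-4-one | CCc1cc(OCOC)cc(OCOC)c1C(=O)c1c(OCOC)cccc1CC(=O)CC1=CC(=O)OC(C)(C)O1
F16 | step 13 | 6-{2-[2-ethyl-4,6-bis(methoxymethoxy)benzoyl]-3-(methoxymethoxy)phenyl}-3,5-dioxohex-1-en-1-one (acylketene) | CCc1cc(OCOC)cc(OCOC)c1C(=O)c1c(OCOC)cccc1CC(=O)CC(=O)C=C=O
F17 | step 13 | 6-({2-[2-ethyl-4,6-bis(methoxymethoxy)benzoyl]-3-(methoxymethoxy)phenyl}methyl)-4-hydroxy-2H-pyran-2-one | CCc1cc(OCOC)cc(OCOC)c1C(=O)c1c(OCOC)cccc1Cc1cc(O)cc(=O)o1
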